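(The numbers in the tables come from a simulation for substances that don't exist; noise was put on by code.)

A catalyst charge as small as 4.3 mol% does not last a run: alpha stalls with 18.6% left-handed substrate unused. So the next flask is a choice, more coupling partner or more free catalyst, judged by the rate at the conversion mark.

| flask | left-handed substrate | right-handed substrate | coupling partner | free catalyst | remark |
|---|---|---|---|---|---|
| alpha | 6.7 mM | 6.7 mM | 2 equiv | 4.3 mol% | run made earlier |
| theta | 15 mM | 15 mM | 2 equiv | 4.3 mol% | run made earlier |
| beta | 10 mM | 10 mM | 4 equiv | 4.3 mol% | run made earlier |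
| flask | 10 mM | 10 mM | 2.00 equiv | 4.3 mol% |  |

| run | time / min | left-handed product / % | left-handed substrate / % |
|---|---|---|---|
| alpha | 0.200 | 13.0 | 36.8 |
| alpha | 0.667 | 24.1 | 26.2 |
| alpha | 1.00 | 28.4 | 23.2 |
| alpha | 1.50 | 29.6 | 20.7 |
| alpha | 2.50 | 30.7 | 18.8 |
| alpha | 3.00 | 31.3 | 18.6 |
| theta | 0.200 | 25.8 | 24.9 |
| theta | 0.667 | 40.6 | 9.6 |
| theta | 1.00 | 43.2 | 7.3 |
| theta | 1.50 | 45.5 | 5.0 |
| theta | 2.50 | 46.8 | 3.4 |
| theta | 3.00 | 46.5 | 3.7 |
| beta | 0.250 | 29.6 | 20.4 |
| beta | 0.833 | 43.3 | 7.4 |
| beta | 1.33 | 45.3 | 5.3 |
| beta | 2.00 | 46.0 | 4.1 |
| beta | 3.00 | 46.1 | 3.6 |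

(standard deviation of a reading: 0.5 percentage points)

- factor on the rate of making left-handed product when 50% of the left-handed substrate and right-handed substrate together are converted if coupling partner is charged twice over
- factor on the rate when 50% of the left-handed substrate and right-handed substrate together are converted if free catalyst is charged at 40 mol% instead

- free catalyst is single-handed; left-handed substrate and right-handed substrate are mirror images of each other, charged as a racemate, each of them at the stated concentration
- the numbers in the tables scatter with a standard deviation of 0.5 percentage points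
- reactions considered so far: 2 free catalyst <-> resting dimer; free catalyst + right-handed substrate <-> catalyst intermediate B; coupling partner + catalyst intermediate A -> free catalyst + left-handed product; free catalyst + left-handed substrate <-> catalyst intermediate A; coupling partner + catalyst intermediate B -> free catalyst + right-handed product; free catalyst -> spent catalyst

Let L be the left-handed substrate, and X = ln(L₀/L), where L₀ is half the total charge. In theta, the gap ln(L/L∞) to the stall level L∞ shrinks from 1.99 at 0.200 min to 0.386 at 1.50 min. That gives the catalyst lifetime τ, the time in which working catalyst falls by a factor e: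

τ = 0.792 min

Each τ saved before the mark multiplies the rate by e. The stall values X∞ are 0.989 for alpha and 2.69 for theta. Their geometric mean gives the flask:

X∞ = 1.63, stall L = 9.79%

The flask's left-handed product therefore stalls near 40.2%, below the mark. The right-handed product is unread, so I place the flask's mark in the tail, at 3.00 min.

Beta is the doubled flask. I place its mark at 0.833 min, with X∞ = 2.63:

dbl ≈ 18.8

Theta against alpha scales every charge by one factor, and beta against the flask doubles the partner, so the difference of their logarithmic slopes in X∞ gives an apparent catalyst order n = 0.550. I extrapolate this reading to 40 mol%, an estimate well outside the runs, so X∞ = 5.57. The same X is then reached at 0.275 min: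

ratio ≈ 107

I would charge catalyst, which gains more than partner. The forecast gave 2.3 (1.6 to 3) and 4 (2.6 to 6.5), because “faster runs arrive with more live catalyst”; my figures are larger.

The flask gives 32.8 and 207, on this scheme:

    2 free catalyst ⇌ resting dimer (K = 1.30 × 10⁵ M⁻¹, k = 130 M⁻¹ s⁻¹)
    free catalyst + right-handed substrate ⇌ catalyst intermediate B (K = 150 M⁻¹, k = 3100 M⁻¹ s⁻¹)
    coupling partner + catalyst intermediate A → free catalyst + left-handed product (k = 350 M⁻¹ s⁻¹)
    free catalyst + left-handed substrate ⇌ catalyst intermediate A (K = 76.0 M⁻¹, k = 840 M⁻¹ s⁻¹)
    coupling partner + catalyst intermediate B → free catalyst + right-handed product (k = 17.0 M⁻¹ s⁻¹)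
    free catalyst → spent catalyst (k = 0.0470 s⁻¹)

The flask reaches the mark at 2.71 min, and at 2.50 min spent catalyst is 70.2% of the catalyst charged. Free catalyst and both intermediates together stand at 43.3% at 0.500 min. Carried forward with τ, that becomes 3.47% at 2.50 min, where the flask holds 3.95%.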